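Follow one molecule.

    intermediate A → target (k1 = 0.222 /s)
    starting material → intermediate A (k2 = 0.189 /s)
    intermediate A ⇌ intermediate B (K3 = 0.40, k3 = 0.202 /s)
    intermediate A ⇌ intermediate C (K4 = 0.104, k4 = 0.0164 /s)
    starting material ⇌ dormant form (K5 = 14.4, k5 = 0.0610 /s)
    target ⇌ isomer of the product (K6 = 1.2, k6 = 0.0247 /s)

| flask | starting material | remark | time |
|---|---|---|---|
| green | 1.6 M | a single well-mixed tank run continuously and read at steady state, 30 s in it on average |  |
| teal | 1.6 M | a closed flask charged with all of it at once and left for 30 s | 30 s |
| grey | 1.6 M | a single well-mixed tank run continuously and read at steady state, 90.0 s in it on average |  |

1. the set-up with the highest amount of target at the outlet or at the end, in percent of the starting material put in ("none" if the first two lie within 2 percentage points) (green / teal / grey / none)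
2. amount of target at the outlet or at the end, in percent of the starting material put in, green
3. amount of target at the outlet or at the end, in percent of the starting material put in, teal
4. amount of target at the outlet or at the end, in percent of the starting material put in, grey

Target and isomer of the product exchange among themselves, whatever feeds them. The pair relaxes at λ, the sum of the forward and back constants of that step, 0.0453 /s, towards a target share q of 45.5%. Product begins as pure target, so its excess over q begins at 54.5%.

Intermediates A and B relax with a half-life of 0.980 s, faster than intermediate A forms target, with a half-life of 3.1 s. A molecule in teal therefore waits 4.00 s as starting material, then 6.77 s among the intermediates, a lag of 10.8 s.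

Let N be λ times the product's time: the mean residence time in a tank, the reading time less the lag in teal. This relaxation count, a Damköhler number, is 1.36 for green, 4.08 for grey and 0.871 for teal. A closed flask multiplies the excess by exp(−N); a tank's balance divides it by one plus N. The target shares are 68.6%, 56.2% and 68.3%.

One number is not enough, since the molecule must also reach the pair. Its chance comes from two forks, counting exit from a tank and return from dormant form: 56.1% in green and 72.0% in grey. Teal's single fork between starting material's two steps gives 75.6%, the highest chance. Multiplied out, target is 38.5% in green, 40.5% in grey and 51.6% in teal, so teal leads.

The forecast gave 38.5% for green, 50.7% for teal and 40.5% for grey, with teal best: “Teal wins, because less target has isomerised.”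

The simulation gives 38.5%, 50.7% and 40.5%, with teal best. Teal's reckoned figure stands 0.90 percentage points above its simulated value. Intermediate A feeds target with a half-life of 3.1 s, shorter than target's forward half-life towards the isomer, 28 s at 30.0 s. Yet by then teal makes target at 0.537 of the rate at which it is used up, and holds 50.7% target and 23.3% isomer of the product. The same flask read at 120 s has a reckoned N of 4.95 with the same lag, and a reckoned target share of 45.9%. It holds 38.6% target against 44.0% isomer of the product, a target share of 46.7%, with dormant form at 16.8%.

(The numbers stand for no real mixture; the run is a simulation.)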